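The target is an (R)-1,1-diarylpropane. After removal of five O-benzyl groups, the retrosynthesis cuts the bond from ring C to the 3-oxo-3-arylpropyl chain (Heck coupling of a ring C bromide with a ring D aryl vinyl ketone).
Ring B is then dismantled: the 4-hydroxyphenyl ring has its oxygen on C4, para to the C1 that sits on the stereocentre, so it is the dehydrogenation product of a 4-substituted cyclohex-2-enone. Cutting its C1–C6 and C2–C3 bonds leaves a CH2–CHO group on the stereocentre plus methyl vinyl ketone.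
The resulting 3-arylpentanal is cut at the stereocentre–ring C bond (asymmetric 1,4-addition of a ring C boronic acid to a ring A pent-2-enoate), and the enoate at C2=C3 (cross-metathesis) and at the ring A–CH2 bond (Kumada coupling).
Forward: the ring A chain (steps 1–3) and the ring C boronic acid (steps 4–5) are joined in step 6; ring B is annulated in step 8 and aromatised in step 9; ring D is attached in step 12 and hydrogenation ends the route.
The single stereocentre is set in step 6 by the (S)-BINAP–rhodium catalyst, while it carries only one aryl group and two different alkyl chains; it has no acidic hydrogen in any later step.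

Key step: step 8

Assumption: the (S)-BINAP–rhodium catalyst is taken to deliver the aryl group to the C2-si (C3-re) face of the (E)-enoate, as it does with simple (E)-3-alkylacrylates, which gives the 3R ester; if the first run shows the opposite sense, (R)-BINAP is used with no other change.

**Step 1**
Reactants: 1 4-bromo-3-methoxyphenol
Product: 2 4-(benzyloxy)-1-bromo-2-methoxybenzene
Conditions: BnBr (1.1 equiv), K2CO3, DMF, rt
Reagents that add atoms: benzyl bromide, BrCc1ccccc1
Why: Williamson ether synthesis, in which the phenoxide formed with K2CO3 displaces bromide from the primary benzylic halide.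

**Step 2**
Reactants: 2 4-(benzyloxy)-1-bromo-2-methoxybenzene
Product: 3 4-(benzyloxy)-1-(but-3-en-1-yl)-2-methoxybenzene
Conditions: CH2=CHCH2CH2MgBr (1.5 equiv), PdCl2(dppf)·CH2Cl2 (3 mol %), THF, 0 °C → reflux
Reagents that add atoms: but-3-en-1-ylmagnesium bromide, C=CCC[Mg]Br
Why: Kumada–Corriu coupling, in which the wide-bite-angle dppf ligand makes reductive elimination from the aryl(alkyl)palladium faster than β-hydride elimination, and the two ether groups are inert to the Grignard reagent.

**Step 3**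
Reactants: 3 4-(benzyloxy)-1-(but-3-en-1-yl)-2-methoxybenzene
Product: 4 ethyl (2E)-5-[4-(benzyloxy)-2-methoxyphenyl]pent-2-enoate
Conditions: ethyl acrylate (3 equiv), second-generation Hoveyda–Grubbs catalyst RuCl2(H2IMes)(=CH-C6H4-2-O-i-Pr) (2 mol %), CH2Cl2, 40 °C
Reagents that add atoms: ethyl acrylate, C=CC(=O)OCC
Why: Olefin cross-metathesis of a terminal alkene with an acrylate, which pair selectively and should give the (E)-enoate under thermodynamic control with loss of ethene.

**Step 4**
Reactants: 5 4,6-dibromobenzene-1,3-diol (4,6-dibromoresorcinol)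
Product: 6 1,5-bis(benzyloxy)-2,4-dibromobenzene
Conditions: BnBr (2.3 equiv), K2CO3, DMF, rt → 50 °C
Reagents that add atoms: benzyl bromide, BrCc1ccccc1
Why: Twofold Williamson ether synthesis on the acidified bromophenol hydroxyl groups, for which carbonate is a sufficient base.

**Step 5**
Reactants: 6 1,5-bis(benzyloxy)-2,4-dibromobenzene
Product: 9 [2,4-bis(benzyloxy)-5-bromophenyl]boronic acid, via aryllithium 7 (not isolated), via lithium triisopropoxyborate 8 (not isolated)
Conditions: n-BuLi (1.0 equiv), THF, −78 °C; B(O-i-Pr)3, −78 °C → rt; 1 M HCl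
Reagents that add atoms: triisopropyl borate, CC(C)OB(OC(C)C)OC(C)C; water, O
Why: Bromine–lithium exchange followed by borylation, in which the two equivalent bromines give one monolithio species with one equivalent of n-BuLi at −78 °C (a second exchange on the aryl anion is slow), the borate traps it as the ate complex and aqueous acid releases the boronic acid.

**Step 6**
Reactants: 4 ethyl (2E)-5-[4-(benzyloxy)-2-methoxyphenyl]pent-2-enoate; 9 [2,4-bis(benzyloxy)-5-bromophenyl]boronic acid
Product: 10 ethyl (3R)-3-[2,4-bis(benzyloxy)-5-bromophenyl]-5-[4-(benzyloxy)-2-methoxyphenyl]pentanoate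
Conditions: 9 (2.5 equiv, in portions), [Rh(nbd)2]BF4 (3 mol %), (S)-BINAP (3.3 mol %), Et3N (1 equiv), 1,4-dioxane/H2O 10:1, 40 °C
Reagents that add atoms: none
Why: Hayashi–Miyaura asymmetric 1,4-addition, in which the aryl group passes from boron to the BINAP–rhodium hydroxide, the enoate inserts into the Rh–aryl bond in the enantio-determining step and water protonates the oxa-π-allylrhodium; (S)-BINAP should present the C2-si (C3-re) face of the (E)-enoate, which gives 3R, and the aryl bromide is inert to monovalent rhodium.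

**Step 7**
Reactants: 10 ethyl (3R)-3-[2,4-bis(benzyloxy)-5-bromophenyl]-5-[4-(benzyloxy)-2-methoxyphenyl]pentanoate
Product: 12 (3R)-3-[2,4-bis(benzyloxy)-5-bromophenyl]-5-[4-(benzyloxy)-2-methoxyphenyl]pentanal, via aluminium hemiacetal 11 (not isolated)
Conditions: i-Bu2AlH (1.1 equiv), CH2Cl2, −78 °C; MeOH, then aq. KNaC4H4O6 (potassium sodium tartrate)
Reagents that add atoms: none
Why: Partial reduction of an ester with i-Bu2AlH, in which the tetrahedral aluminium hemiacetal is stable at −78 °C and collapses to the aldehyde only on work-up after the excess hydride is destroyed, while the stereocentre β to the carbonyl group is not touched.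

**Step 8**
Reactants: 12 (3R)-3-[2,4-bis(benzyloxy)-5-bromophenyl]-5-[4-(benzyloxy)-2-methoxyphenyl]pentanal; 13 methyl vinyl ketone (but-3-en-2-one)
Product: 16 4-{(1R)-1-[2,4-bis(benzyloxy)-5-bromophenyl]-3-[4-(benzyloxy)-2-methoxyphenyl]propyl}cyclohex-2-en-1-one (both C4 epimers), via keto aldehyde 14 (not isolated), via ketol 15 (not isolated)
Conditions: 13 (1.5 equiv), Et2NSiMe3 (20 mol %), MeCN, reflux; evaporate; KOH (aq.), n-Bu4NOH (cat.), THF/Et2O, rt → reflux
Reagents that add atoms: none
Why: The diethylamine released from Et2NSiMe3 condenses with aldehyde 12 to an enamine whose nucleophilic carbon (the aldehyde α-carbon, the future C1 of ring B) adds to the terminal carbon of 13, and hydrolysis of the iminium ion returns the amine and leaves keto aldehyde 14. Hydroxide then forms the methyl-side enolate of the ketone, which attacks the aldehyde carbonyl in a 6-(enolexo)-exo-trig aldol closure to ketol 15, and E1cB loss of water gives the conjugated enone 16; this is a Robinson annulation of an aldehyde with methyl vinyl ketone, the known route from 3-substituted propanals to 4-substituted cyclohex-2-enones. The other possible aldol closures would give four-membered rings and do not compete, so the carbonyl oxygen must end on the ring carbon opposite the point of attachment, which is the para pattern of the 4-hydroxyphenyl group. The only new stereocentre, ring carbon C4, forms without control next to the existing centre and is left as a mixture because step 9 removes it. The selectivity needed is chemoselectivity for the cross Michael addition over aldehyde self-aldol reaction and enone oligomerisation; it is favoured by the neutral enamine conditions (no free enolate, base added only once the α-carbon is alkylated) and by the branching next to the α-CH2 group, which slows self-condensation. The exocyclic (R) centre is β to the aldehyde carbonyl, carries no acidic hydrogen at any stage and so cannot epimerise.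

**Step 9**
Reactants: 16 4-{(1R)-1-[2,4-bis(benzyloxy)-5-bromophenyl]-3-[4-(benzyloxy)-2-methoxyphenyl]propyl}cyclohex-2-en-1-one
Product: 19 4-{(1R)-1-[2,4-bis(benzyloxy)-5-bromophenyl]-3-[4-(benzyloxy)-2-methoxyphenyl]propyl}phenol, via silyl dienol ether 17 (not isolated), via cyclohexadienone 18 (not isolated)
Conditions: Me3SiOTf (1.3 equiv), Et3N (2 equiv), CH2Cl2, 0 °C; evaporate, filter through pentane; Pd(OAc)2 (1.05 equiv), MeCN, rt
Reagents that add atoms: none
Why: Ito–Saegusa dehydrogenation, in which soft enolisation at C6 gives the cross-conjugated silyl dienol ether 17, Pd(OAc)2 palladates C6 and β-hydride elimination gives the 4-monosubstituted cyclohexa-2,5-dienone 18, a keto tautomer that should aromatise at once to the phenol and so erase the uncontrolled ring centre, while the C–Br bond is inert to divalent palladium without a phosphine and the exocyclic stereocentre is never deprotonated.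

**Step 10**
Reactants: 19 4-{(1R)-1-[2,4-bis(benzyloxy)-5-bromophenyl]-3-[4-(benzyloxy)-2-methoxyphenyl]propyl}phenol
Product: 20 1,5-bis(benzyloxy)-2-bromo-4-{(1R)-3-[4-(benzyloxy)-2-methoxyphenyl]-1-[4-(benzyloxy)phenyl]propyl}benzene
Conditions: BnBr (1.2 equiv), K2CO3, DMF, rt
Reagents that add atoms: benzyl bromide, BrCc1ccccc1
Why: Williamson ether synthesis, which caps the new phenol so that its phenoxide cannot add to the aryl vinyl ketone under the basic conditions of step 12 and leaves one kind of protecting group for the final step.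

**Step 11**
Reactants: 21 1-[4-(benzyloxy)phenyl]ethan-1-one (4'-(benzyloxy)acetophenone, commercial)
Product: 23 1-[4-(benzyloxy)phenyl]prop-2-en-1-one, via Mannich base 22 (not isolated)
Conditions: (CH2O)n (2 equiv), i-Pr2NH2+ CF3CO2− (1 equiv), CF3CO2H (10 mol %), THF, reflux; used at once
Reagents that add atoms: formaldehyde (as paraformaldehyde), C=O
Why: Mannich condensation of the methyl ketone with the iminium ion from formaldehyde and diisopropylamine, followed by β-elimination of the bulky amine from the Mannich base, a known direct α-methylenation of aryl methyl ketones.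

**Step 12**
Reactants: 20 1,5-bis(benzyloxy)-2-bromo-4-{(1R)-3-[4-(benzyloxy)-2-methoxyphenyl]-1-[4-(benzyloxy)phenyl]propyl}benzene; 23 1-[4-(benzyloxy)phenyl]prop-2-en-1-one
Product: 24 (2E)-3-(2,4-bis(benzyloxy)-5-{(1R)-3-[4-(benzyloxy)-2-methoxyphenyl]-1-[4-(benzyloxy)phenyl]propyl}phenyl)-1-[4-(benzyloxy)phenyl]prop-2-en-1-one
Conditions: 23 (1.5 equiv), Pd2(dba)3 (2.5 mol %), [HP(t-Bu)3]BF4 (10 mol %), Cy2NMe (1.5 equiv), BHT (trace), 1,4-dioxane, 70 °C
Reagents that add atoms: none
Why: Mizoroki–Heck reaction, in which the bulky electron-rich P(t-Bu)3 ligand lets zerovalent palladium insert into the electron-rich, ortho-alkoxylated C–Br bond at moderate temperature, the arylpalladium adds to the unsubstituted alkene carbon of 23 and syn β-hydride elimination gives the (E)-enone.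

**Step 13**
Reactants: 24 (2E)-3-(2,4-bis(benzyloxy)-5-{(1R)-3-[4-(benzyloxy)-2-methoxyphenyl]-1-[4-(benzyloxy)phenyl]propyl}phenyl)-1-[4-(benzyloxy)phenyl]prop-2-en-1-one
Product: 25 3-{2,4-dihydroxy-5-[(1R)-3-(4-hydroxy-2-methoxyphenyl)-1-(4-hydroxyphenyl)propyl]phenyl}-1-(4-hydroxyphenyl)propan-1-one (CNP0253987.1)
Conditions: H2 (1 atm), 10 % Pd/C, EtOAc/MeOH 1:1, rt
Reagents that add atoms: none
Why: Heterogeneous catalytic hydrogenation saturates the enone C=C bond and hydrogenolyses the five benzyl ethers in one operation; it is stopped after six equivalents of hydrogen so that the more slowly reduced, electron-rich aryl ketone is kept, and the diarylmethine stereocentre has no C–O bond that could be cleaved.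

**Compound list**

1 | 4-bromo-3-methoxyphenol | COc1cc(O)ccc1Br | starting material
2 | 4-(benzyloxy)-1-bromo-2-methoxybenzene | COc1cc(OCc2ccccc2)ccc1Br | intermediate
3 | 4-(benzyloxy)-1-(but-3-en-1-yl)-2-methoxybenzene | COc1cc(OCc2ccccc2)ccc1CCC=C | intermediate
4 | ethyl (2E)-5-[4-(benzyloxy)-2-methoxyphenyl]pent-2-enoate | CCOC(=O)/C=C/CCc1ccc(OCc2ccccc2)cc1OC | intermediate
5 | 4,6-dibromobenzene-1,3-diol (4,6-dibromoresorcinol) | Oc1cc(O)c(Br)cc1Br | starting material
6 | 1,5-bis(benzyloxy)-2,4-dibromobenzene | Brc1cc(Br)c(OCc2ccccc2)cc1OCc1ccccc1 | intermediate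
7 | [2,4-bis(benzyloxy)-5-bromophenyl]lithium (not isolated) | [Li]c1cc(Br)c(OCc2ccccc2)cc1OCc1ccccc1 | intermediate
8 | lithium [2,4-bis(benzyloxy)-5-bromophenyl]tri(propan-2-yloxy)borate (not isolated) | [Li+].CC(C)O[B-](OC(C)C)(OC(C)C)c1cc(Br)c(OCc2ccccc2)cc1OCc1ccccc1 | intermediate
9 | [2,4-bis(benzyloxy)-5-bromophenyl]boronic acid | OB(O)c1cc(Br)c(OCc2ccccc2)cc1OCc1ccccc1 | intermediate
10 | ethyl (3R)-3-[2,4-bis(benzyloxy)-5-bromophenyl]-5-[4-(benzyloxy)-2-methoxyphenyl]pentanoate | COc1cc(OCc2ccccc2)ccc1CC[C@H](CC(=O)OCC)c1cc(Br)c(OCc2ccccc2)cc1OCc1ccccc1 | intermediate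
11 | diisobutylaluminium alkoxide of the ethyl hemiacetal of 12, (3R), hemiacetal carbon unassigned (not isolated) | COc1cc(OCc2ccccc2)ccc1CC[C@H](CC(OCC)O[Al](CC(C)C)CC(C)C)c1cc(Br)c(OCc2ccccc2)cc1OCc1ccccc1 | intermediate
12 | (3R)-3-[2,4-bis(benzyloxy)-5-bromophenyl]-5-[4-(benzyloxy)-2-methoxyphenyl]pentanal | COc1cc(OCc2ccccc2)ccc1CC[C@H](CC=O)c1cc(Br)c(OCc2ccccc2)cc1OCc1ccccc1 | intermediate
13 | methyl vinyl ketone (but-3-en-2-one) | CC(=O)C=C | starting material
14 | 2-{(1R)-1-[2,4-bis(benzyloxy)-5-bromophenyl]-3-[4-(benzyloxy)-2-methoxyphenyl]propyl}-5-oxohexanal, C2 epimers (not isolated) | COc1cc(OCc2ccccc2)ccc1CC[C@H](C(C=O)CCC(C)=O)c1cc(Br)c(OCc2ccccc2)cc1OCc1ccccc1 | intermediate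
15 | 4-{(1R)-1-[2,4-bis(benzyloxy)-5-bromophenyl]-3-[4-(benzyloxy)-2-methoxyphenyl]propyl}-3-hydroxycyclohexan-1-one, ring centres unassigned (not isolated) | COc1cc(OCc2ccccc2)ccc1CC[C@H](C1CCC(=O)CC1O)c1cc(Br)c(OCc2ccccc2)cc1OCc1ccccc1 | intermediate
16 | 4-{(1R)-1-[2,4-bis(benzyloxy)-5-bromophenyl]-3-[4-(benzyloxy)-2-methoxyphenyl]propyl}cyclohex-2-en-1-one, both C4 epimers | COc1cc(OCc2ccccc2)ccc1CC[C@H](C1C=CC(=O)CC1)c1cc(Br)c(OCc2ccccc2)cc1OCc1ccccc1 | intermediate
17 | [(4-{(1R)-1-[2,4-bis(benzyloxy)-5-bromophenyl]-3-[4-(benzyloxy)-2-methoxyphenyl]propyl}cyclohexa-1,5-dien-1-yl)oxy]trimethylsilane, C4 epimers (not isolated) | COc1cc(OCc2ccccc2)ccc1CC[C@H](C1C=CC(O[Si](C)(C)C)=CC1)c1cc(Br)c(OCc2ccccc2)cc1OCc1ccccc1 | intermediate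
18 | 4-{(1R)-1-[2,4-bis(benzyloxy)-5-bromophenyl]-3-[4-(benzyloxy)-2-methoxyphenyl]propyl}cyclohexa-2,5-dien-1-one (not isolated) | COc1cc(OCc2ccccc2)ccc1CC[C@H](C1C=CC(=O)C=C1)c1cc(Br)c(OCc2ccccc2)cc1OCc1ccccc1 | intermediate
19 | 4-{(1R)-1-[2,4-bis(benzyloxy)-5-bromophenyl]-3-[4-(benzyloxy)-2-methoxyphenyl]propyl}phenol | COc1cc(OCc2ccccc2)ccc1CC[C@H](c1ccc(O)cc1)c1cc(Br)c(OCc2ccccc2)cc1OCc1ccccc1 | intermediate
20 | 1,5-bis(benzyloxy)-2-bromo-4-{(1R)-3-[4-(benzyloxy)-2-methoxyphenyl]-1-[4-(benzyloxy)phenyl]propyl}benzene | COc1cc(OCc2ccccc2)ccc1CC[C@H](c1ccc(OCc2ccccc2)cc1)c1cc(Br)c(OCc2ccccc2)cc1OCc1ccccc1 | intermediate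
21 | 1-[4-(benzyloxy)phenyl]ethan-1-one | CC(=O)c1ccc(OCc2ccccc2)cc1 | starting material
22 | 1-[4-(benzyloxy)phenyl]-3-[di(propan-2-yl)amino]propan-1-one (not isolated) | CC(C)N(C(C)C)CCC(=O)c1ccc(OCc2ccccc2)cc1 | intermediate
23 | 1-[4-(benzyloxy)phenyl]prop-2-en-1-one | C=CC(=O)c1ccc(OCc2ccccc2)cc1 | intermediate
24 | (2E)-3-(2,4-bis(benzyloxy)-5-{(1R)-3-[4-(benzyloxy)-2-methoxyphenyl]-1-[4-(benzyloxy)phenyl]propyl}phenyl)-1-[4-(benzyloxy)phenyl]prop-2-en-1-one | COc1cc(OCc2ccccc2)ccc1CC[C@H](c1ccc(OCc2ccccc2)cc1)c1cc(/C=C/C(=O)c2ccc(OCc3ccccc3)cc2)c(OCc2ccccc2)cc1OCc1ccccc1 | intermediate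
25 | 3-{2,4-dihydroxy-5-[(1R)-3-(4-hydroxy-2-methoxyphenyl)-1-(4-hydroxyphenyl)propyl]phenyl}-1-(4-hydroxyphenyl)propan-1-one | COc1cc(O)ccc1CC[C@H](c1ccc(O)cc1)c1cc(CCC(=O)c2ccc(O)cc2)c(O)cc1O | target

**Step count**

Total step count: 13.
Longest linear sequence: 10 steps (steps 1, 2, 3, 6, 7, 8, 9, 10, 12, 13).

**Steps most likely to fail**

Step 6. Aryl transfer from the ortho-alkoxylated, electron-rich boronic acid may be slow, so that protodeboronation in the aqueous basic medium outruns insertion, or the catalyst may discriminate the enoate faces insufficiently. The fallback replaces catalyst control by auxiliary control; it sets out from alkene 3 and aryllithium 7 and comes back at ester 10. Alkene 3 is cross-metathesised, with the ruthenium catalyst of step 3, with commercial (4S)-3-acryloyl-4-phenyl-1,3-oxazolidin-2-one to give (4S)-3-{(2E)-5-[4-(benzyloxy)-2-methoxyphenyl]pent-2-enoyl}-4-phenyl-1,3-oxazolidin-2-one F1. Aryllithium 7, made as in step 5, is transmetalated with MgBr2·OEt2 to [2,4-bis(benzyloxy)-5-bromophenyl]magnesium bromide F2. With CuBr·SMe2 in THF at −40 °C this should add to the magnesium-chelated s-cis imide from the face away from the 4-phenyl group, giving (4S)-3-{(3R)-3-[2,4-bis(benzyloxy)-5-bromophenyl]-5-[4-(benzyloxy)-2-methoxyphenyl]pentanoyl}-4-phenyl-1,3-oxazolidin-2-one F3. Ethanolysis with EtOMgBr in EtOH/THF at 0 °C removes the auxiliary and gives ester 10.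

Step 8. Self-aldol condensation of the aldehyde and oligomerisation of methyl vinyl ketone may outrun the cross Michael addition at the branched α-position, or the aldol closure may stall. The fallback forms the same two ring bonds but replaces the Michael addition by alkylation with a masked methyl vinyl ketone; it sets out from aldehyde 12 and comes back at keto aldehyde 14, which is closed to enone 16 with the KOH/n-Bu4NOH of step 8. Aldehyde 12 is condensed with cyclohexylamine over MgSO4 to (3R)-3-[2,4-bis(benzyloxy)-5-bromophenyl]-5-[4-(benzyloxy)-2-methoxyphenyl]-N-cyclohexylpentan-1-imine F4. LiN(i-Pr)2 in THF at −78 °C converts it into the lithium aza-enolate F5, which is alkylated with 2-(2-bromoethyl)-2-methyl-1,3-dioxolane to the ketal imine (3R)-3-[2,4-bis(benzyloxy)-5-bromophenyl]-5-[4-(benzyloxy)-2-methoxyphenyl]-N-cyclohexyl-2-[2-(2-methyl-1,3-dioxolan-2-yl)ethyl]pentan-1-imine F6. Aqueous oxalic acid in THF hydrolyses the imine and the ketal to 14.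

Step 12. Oxidative addition into the electron-rich, ortho-alkoxylated aryl bromide may be slower than polymerisation of the aryl vinyl ketone. The fallback builds the same enone by aldol condensation instead of a palladium coupling; it sets out from bromide 20 and ketone 21 and comes back at chalcone 24. Bromine–lithium exchange on 20 with n-BuLi in THF at −78 °C gives the aryllithium (2,4-bis(benzyloxy)-5-{(1R)-3-[4-(benzyloxy)-2-methoxyphenyl]-1-[4-(benzyloxy)phenyl]propyl}phenyl)lithium F7. Trapping with DMF gives 2,4-bis(benzyloxy)-5-{(1R)-3-[4-(benzyloxy)-2-methoxyphenyl]-1-[4-(benzyloxy)phenyl]propyl}benzaldehyde F8. Claisen–Schmidt condensation of F8 with ketone 21 (KOH, EtOH/THF, rt) gives the (E)-chalcone 24.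

**Further compounds**

F1 | step 6 | (4S)-3-{(2E)-5-[4-(benzyloxy)-2-methoxyphenyl]pent-2-enoyl}-4-phenyl-1,3-oxazolidin-2-one | COc1cc(OCc2ccccc2)ccc1CC/C=C/C(=O)N1[C@@H](c2ccccc2)COC1=O
F2 | step 6 | [2,4-bis(benzyloxy)-5-bromophenyl]magnesium bromide | Br[Mg]c1cc(Br)c(OCc2ccccc2)cc1OCc1ccccc1
F3 | step 6 | (4S)-3-{(3R)-3-[2,4-bis(benzyloxy)-5-bromophenyl]-5-[4-(benzyloxy)-2-methoxyphenyl]pentanoyl}-4-phenyl-1,3-oxazolidin-2-one | COc1cc(OCc2ccccc2)ccc1CC[C@H](CC(=O)N1[C@@H](c2ccccc2)COC1=O)c1cc(Br)c(OCc2ccccc2)cc1OCc1ccccc1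
F4 | step 8 | (3R)-3-[2,4-bis(benzyloxy)-5-bromophenyl]-5-[4-(benzyloxy)-2-methoxyphenyl]-N-cyclohexylpentan-1-imine | COc1cc(OCc2ccccc2)ccc1CC[C@H](C/C=N/C1CCCCC1)c1cc(Br)c(OCc2ccccc2)cc1OCc1ccccc1
F5 | step 8 | lithium aza-enolate of F4 (lithium N-cyclohexyl enamide, C=C geometry not controlled) | COc1cc(OCc2ccccc2)ccc1CC[C@H](C=CN([Li])C1CCCCC1)c1cc(Br)c(OCc2ccccc2)cc1OCc1ccccc1
F6 | step 8 | (3R)-3-[2,4-bis(benzyloxy)-5-bromophenyl]-5-[4-(benzyloxy)-2-methoxyphenyl]-N-cyclohexyl-2-[2-(2-methyl-1,3-dioxolan-2-yl)ethyl]pentan-1-imine, C2 epimers | COc1cc(OCc2ccccc2)ccc1CC[C@H](C(/C=N/C1CCCCC1)CCC1(C)OCCO1)c1cc(Br)c(OCc2ccccc2)cc1OCc1ccccc1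
F7 | step 12 | (2,4-bis(benzyloxy)-5-{(1R)-3-[4-(benzyloxy)-2-methoxyphenyl]-1-[4-(benzyloxy)phenyl]propyl}phenyl)lithium | COc1cc(OCc2ccccc2)ccc1CC[C@H](c1ccc(OCc2ccccc2)cc1)c1cc([Li])c(OCc2ccccc2)cc1OCc1ccccc1
F8 | step 12 | 2,4-bis(benzyloxy)-5-{(1R)-3-[4-(benzyloxy)-2-methoxyphenyl]-1-[4-(benzyloxy)phenyl]propyl}benzaldehyde | COc1cc(OCc2ccccc2)ccc1CC[C@H](c1ccc(OCc2ccccc2)cc1)c1cc(C=O)c(OCc2ccccc2)cc1OCc1ccccc1
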